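**Strategy**

Everything rests on disconnecting C1–C2 of the cyclohexenone, the bond between the carbonyl carbon and the cis-alkene carbon. The key step exploits the β-hydroxy ketone array O–C5–C6–C1 of the six-membered ring: it is pre-tied as a strained four-membered oxetan-2-one, so the precursor is a β-lactone whose quaternary carbon carries the nonadecyl chain and a (Z)-3-iodoallyl arm. Iodine–lithium exchange makes C2 a cis-alkenyl carbanion that attacks the lactone carbonyl: in one operation the carbocycle closes, the lactone opens with release of strain, and the enone and the free tertiary C5 hydroxyl appear at their final oxidation level. C5 is set earlier by a catalytic asymmetric epoxidation.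

Key step: step 8

Remark: ring atoms carry the numbering of the target throughout (C1 carbonyl, C2=C3, C4, C5 carbinol, C6); in step 2 the ligand antipode is assumed to be the one that delivers the (R)-epoxide, and the facial sense would have to be confirmed before committing material.

**Route**

Step 1
Reactants: 1 3-methylbut-3-en-1-ol (isoprenol); 2 1-bromooctadecane
Product: 4 3-methylidenedocosan-1-ol, via dilithio isoprenol 3 (not isolated)
Conditions: n-BuLi (2.2 equiv), TMEDA, Et2O/hexane, 0 °C to rt; then 2, THF, −78 °C to rt; H2O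
Reagents that add atoms: none
Why: Alkoxide-directed allylic lithiation gives the symmetrical 2-substituted allyl dianion 3, and its SN2 C-alkylation by the primary bromide (dianion alkylation) gives the same 1,1-disubstituted alkene at either CH2 terminus, with no stereocentre formed.

Step 2
Reactants: 4 3-methylidenedocosan-1-ol
Product: 5 (R)-2-(2-nonadecyloxiran-2-yl)ethan-1-ol
Conditions: Hf(Ot-Bu)4 (cat.), C2-symmetric bishydroxamic acid ligand derived from trans-cyclohexane-1,2-diamine (cat.), cumene hydroperoxide, DMPU, 4 Å MS, toluene, 0 °C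
Reagents that add atoms: cumene hydroperoxide, CC(C)(OO)c1ccccc1
Why: Hydroxyl-directed catalytic asymmetric epoxidation of a homoallylic alcohol by a tetravalent hafnium–bishydroxamic acid peroxo complex: the alcohol binds the metal and the C2-symmetric ligand lets oxygen reach only one face of the 1,1-disubstituted alkene, so the chosen ligand antipode sets the quaternary centre (later C5) as R.

Step 3
Reactants: 5 (R)-2-(2-nonadecyloxiran-2-yl)ethan-1-ol
Product: 6 (S)-3-(prop-2-yn-1-yl)docosane-1,3-diol
Conditions: lithium acetylide–ethylenediamine complex (4 equiv), DMSO/THF, rt to 40 °C; H2O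
Reagents that add atoms: lithium acetylide, [Li]C#C
Why: SN2 opening of the 2,2-disubstituted epoxide by acetylide at its unsubstituted CH2 terminus, with the primary hydroxyl carried as its lithium alkoxide; no bond to the quaternary carbon is broken, so the configuration is retained and only the descriptor changes.

Step 4
Reactants: 6 (S)-3-(prop-2-yn-1-yl)docosane-1,3-diol
Product: 7 (S)-3-(3-iodoprop-2-yn-1-yl)docosane-1,3-diol
Conditions: NIS (1.1 equiv), AgNO3 (10 mol %), acetone, rt, dark
Reagents that add atoms: N-iodosuccinimide, O=C1CCC(=O)N1I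
Why: Silver-catalysed electrophilic iodination of the terminal alkyne C–H through the silver acetylide, which leaves both hydroxyl groups untouched.

Step 5
Reactants: 7 (S)-3-(3-iodoprop-2-yn-1-yl)docosane-1,3-diol
Product: 8 (S)-3-[(2Z)-3-iodoprop-2-en-1-yl]docosane-1,3-diol
Conditions: 2-nitrobenzenesulfonylhydrazide, Et3N, THF/i-PrOH, rt
Reagents that add atoms: none
Why: Diimide reduction: diimide formed in situ from the sulfonylhydrazide transfers H2 in a concerted syn fashion to the iodoalkyne, which fixes the Z geometry of the iodoalkene without touching the C–I bond or the stereocentre.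

Step 6
Reactants: 8 (S)-3-[(2Z)-3-iodoprop-2-en-1-yl]docosane-1,3-diol
Product: 10 (S)-3-hydroxy-3-[(2Z)-3-iodoprop-2-en-1-yl]docosanoic acid, via hydroxy aldehyde 9 (not isolated)
Conditions: TEMPO (20 mol %), PhI(OAc)2 (2.5 equiv), MeCN/H2O 1:1, rt
Reagents that add atoms: water, O
Why: Oxoammonium (TEMPO) oxidation is selective for the primary alcohol and, in the presence of water, carries aldehyde 9 through its hydrate to the carboxylic acid, while the tertiary alcohol and the alkenyl iodide are inert.

Step 7
Reactants: 10 (S)-3-hydroxy-3-[(2Z)-3-iodoprop-2-en-1-yl]docosanoic acid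
Product: 12 (S)-4-[(2Z)-3-iodoprop-2-en-1-yl]-4-nonadecyloxetan-2-one, via mixed sulfonic anhydride 11 (not isolated)
Conditions: PhSO2Cl (2 equiv), pyridine, 0 to 4 °C
Reagents that add atoms: none
Why: β-Lactonisation by carboxyl activation: the mixed anhydride 11 is attacked at its acyl carbon by the tertiary hydroxyl (4-exo-trig), so the C–O bond at the stereocentre is never broken and the configuration is retained.

Step 8
Reactants: 12 (S)-4-[(2Z)-3-iodoprop-2-en-1-yl]-4-nonadecyloxetan-2-one
Product: 16 (S)-5-hydroxy-5-nonadecylcyclohex-2-en-1-one, via alkenyllithium 13 (not isolated), via bridged alkoxide 14 (not isolated), via lithium alkoxide 15 (not isolated)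
Conditions: t-BuLi (2.1 equiv), THF/Et2O/pentane 4:1:1, 0.01 M, −105 to −78 °C; AcOH/THF, −78 °C
Reagents that add atoms: none
Why: Iodine–lithium exchange, expected to be faster at −105 °C than addition of tert-butyllithium to the lactone, gives the configurationally stable (Z)-alkenyllithium 13, whose carbanion C2 adds to the lactone carbonyl C1 to give the bridged tetrahedral alkoxide 14; collapse of 14 cleaves the acyl C–O bond of the four-membered ring, releases its strain and gives the lithium alkoxide 15 of the β-hydroxy enone. The closest known reaction types are the Parham cyclisation (halogen–lithium exchange followed by intramolecular acylation by a carboxylic acid derivative) and the acyl–oxygen opening of β-lactones by organolithiums to β-hydroxy ketones. The six-membered carbocycle closes in the 6-exo-trig mode (C2 onto the C1=O that is exocyclic to the forming ring) while the oxetanone opens. No new stereocentre remains in the product: C5 is carried from step 2 because none of its bonds is broken, and the bridgehead centre of 14 is dictated by the bicycle and lost on collapse. The step needs acylation to beat proton transfer from the lactone CH2 and intermolecular addition, which the Z geometry (C2 held over the lactone face), the high electrophilicity of the strained carbonyl and high dilution should secure; over-addition is excluded because each molecule carries one carbanion and the second equivalent of tert-butyllithium is consumed by tert-butyl iodide. The cold acidic quench should keep 15 from retro-aldol cleavage or dehydration to the phenol.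

**Compound list**

1 | 3-methylbut-3-en-1-ol (isoprenol) | CC(=C)CCO | starting material
2 | 1-bromooctadecane | CCCCCCCCCCCCCCCCCCBr | starting material
3 | dilithiated 3-methylbut-3-en-1-ol (lithium 3-(lithiomethyl)but-3-en-1-olate) | [Li]CC(=C)CCO[Li] | intermediate
4 | 3-methylidenedocosan-1-ol | C=C(CCO)CCCCCCCCCCCCCCCCCCC | intermediate
5 | (R)-2-(2-nonadecyloxiran-2-yl)ethan-1-ol | CCCCCCCCCCCCCCCCCCC[C@@]1(CCO)CO1 | intermediate
6 | (S)-3-(prop-2-yn-1-yl)docosane-1,3-diol | CCCCCCCCCCCCCCCCCCC[C@@](O)(CCO)CC#C | intermediate
7 | (S)-3-(3-iodoprop-2-yn-1-yl)docosane-1,3-diol | CCCCCCCCCCCCCCCCCCC[C@@](O)(CCO)CC#CI | intermediate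
8 | (S)-3-[(2Z)-3-iodoprop-2-en-1-yl]docosane-1,3-diol | CCCCCCCCCCCCCCCCCCC[C@@](O)(CCO)C/C=C\I | intermediate
9 | (S)-3-hydroxy-3-[(2Z)-3-iodoprop-2-en-1-yl]docosanal | CCCCCCCCCCCCCCCCCCC[C@@](O)(CC=O)C/C=C\I | intermediate
10 | (S)-3-hydroxy-3-[(2Z)-3-iodoprop-2-en-1-yl]docosanoic acid | CCCCCCCCCCCCCCCCCCC[C@@](O)(CC(=O)O)C/C=C\I | intermediate
11 | benzenesulfonic (S)-3-hydroxy-3-[(2Z)-3-iodoprop-2-en-1-yl]docosanoic anhydride | CCCCCCCCCCCCCCCCCCC[C@@](O)(CC(=O)OS(=O)(=O)c1ccccc1)C/C=C\I | intermediate
12 | (S)-4-[(2Z)-3-iodoprop-2-en-1-yl]-4-nonadecyloxetan-2-one | CCCCCCCCCCCCCCCCCCC[C@]1(OC(=O)C1)C/C=C\I | intermediate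
13 | (S)-4-[(2Z)-3-lithioprop-2-en-1-yl]-4-nonadecyloxetan-2-one | CCCCCCCCCCCCCCCCCCC[C@]1(OC(=O)C1)C\C=C/[Li] | intermediate
14 | lithium 5-nonadecyl-6-oxabicyclo[3.1.1]hept-2-en-1-olate (the one bridged diastereomer the bicycle allows) | CCCCCCCCCCCCCCCCCCC[C@]12CC=C[C@](O[Li])(C1)O2 | intermediate
15 | lithium (S)-1-nonadecyl-5-oxocyclohex-3-en-1-olate | CCCCCCCCCCCCCCCCCCC[C@]1(O[Li])CC=CC(=O)C1 | intermediate
16 | (S)-5-hydroxy-5-nonadecylcyclohex-2-en-1-one | CCCCCCCCCCCCCCCCCCC[C@]1(O)CC=CC(=O)C1 | target

Total step count: 8
Longest linear sequence: 8 steps (from 1 or 2 to 16)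

**Steps most likely to fail**

1. Step 8 (key step).
   - What may go wrong: addition of tert-butyllithium to the strained carbonyl before the exchange is complete; proton transfer from the lactone CH2 to the alkenyllithium; retro-aldol opening or dehydration of the lithium aldolate if the mixture warms before the quench.
   - Fallback (sets out from 8, comes back at 16): oxidation of 8 with TEMPO/PhI(OAc)2 in dry CH2Cl2 should stop at aldehyde 9, which is then isolated. An intramolecular Nozaki–Hiyama–Kishi reaction (CrCl2, NiCl2 cat., DMSO/THF, high dilution) would form the same C1–C2 bond and should give (5S)-5-nonadecylcyclohex-2-ene-1,5-diol F1 as a mixture at C1. MnO2 in CH2Cl2 should oxidise only the allylic secondary alcohol and give 16.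

2. Step 2.
   - What may go wrong: poor facial discrimination, because both alkene substituents are unbranched CH2 groups, and slow turnover with the waxy substrate.
   - Fallback (sets out from 2, comes back at 12): the centre is set by a Sharpless asymmetric epoxidation instead, and C1 is brought in as carbon monoxide.
   - 2-Methylprop-2-en-1-ol F2 is converted into its dianion, dilithiated 2-methylprop-2-en-1-ol F3 (n-BuLi, TMEDA), which is alkylated with 2 to give 2-methylidenehenicosan-1-ol F4.
   - Epoxidation [Ti(Oi-Pr)4, D-(−)-diethyl tartrate (the antipode that gives (R)-2-alkylglycidols), t-BuOOH, 4 Å MS, CH2Cl2, −20 °C] should give (R)-(2-nonadecyloxiran-2-yl)methanol F5.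
   - TsCl/Et3N should give (S)-(2-nonadecyloxiran-2-yl)methyl 4-methylbenzenesulfonate F6.
   - Lithium acetylide opens the epoxide CH2, and the resulting alkoxide, lithium (S)-2-nonadecyl-1-(tosyloxy)pent-4-yn-2-olate F7, displaces the tosylate to give (S)-2-nonadecyl-2-(prop-2-yn-1-yl)oxirane F8.
   - NIS/AgNO3 should give (S)-2-(3-iodoprop-2-yn-1-yl)-2-nonadecyloxirane F9, and diimide (as in step 5) (S)-2-[(2Z)-3-iodoprop-2-en-1-yl]-2-nonadecyloxirane F10.
   - Ring-expanding carbonylation (CO, [(salph)Al(THF)2][Co(CO)4], THF) should insert CO into the CH2–O bond with retention at the quaternary carbon and give 12.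

3. Step 5.
   - What may go wrong: over-reduction of the iodoalkene to the alkyl iodide and incomplete conversion, giving mixtures that are hard to separate.
   - Fallback (sets out from 5, comes back at 8): copper-catalysed opening of epoxide 5 with vinylmagnesium bromide (CuI cat., THF, −30 °C) should give (S)-3-(prop-2-en-1-yl)docosane-1,3-diol F11. Ozonolysis (O3, CH2Cl2/MeOH, −78 °C; PPh3) should give (R)-3,5-dihydroxy-3-nonadecylpentanal F12, expected to rest as its six-membered lactol. Stork–Zhao olefination with excess Ph3P=CHI (from iodomethyltriphenylphosphonium iodide and NaHMDS, THF/HMPA, −78 °C) sets the Z-iodoalkene in the Wittig step and should give 8.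

**Further compounds**

F1 | step 8 | (5S)-5-nonadecylcyclohex-2-ene-1,5-diol (mixture at C1) | CCCCCCCCCCCCCCCCCCC[C@]1(O)CC=CC(O)C1
F2 | step 2 | 2-methylprop-2-en-1-ol | CC(=C)CO
F3 | step 2 | dilithiated 2-methylprop-2-en-1-ol | [Li]CC(=C)CO[Li]
F4 | step 2 | 2-methylidenehenicosan-1-ol | C=C(CO)CCCCCCCCCCCCCCCCCCC
F5 | step 2 | (R)-(2-nonadecyloxiran-2-yl)methanol | CCCCCCCCCCCCCCCCCCC[C@@]1(CO)CO1
F6 | step 2 | (S)-(2-nonadecyloxiran-2-yl)methyl 4-methylbenzenesulfonate | CCCCCCCCCCCCCCCCCCC[C@@]1(COS(=O)(=O)c2ccc(C)cc2)CO1
F7 | step 2 | lithium (S)-2-nonadecyl-1-(tosyloxy)pent-4-yn-2-olate | CCCCCCCCCCCCCCCCCCC[C@@](O[Li])(COS(=O)(=O)c1ccc(C)cc1)CC#C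
F8 | step 2 | (S)-2-nonadecyl-2-(prop-2-yn-1-yl)oxirane | CCCCCCCCCCCCCCCCCCC[C@@]1(CO1)CC#C
F9 | step 2 | (S)-2-(3-iodoprop-2-yn-1-yl)-2-nonadecyloxirane | CCCCCCCCCCCCCCCCCCC[C@@]1(CO1)CC#CI
F10 | step 2 | (S)-2-[(2Z)-3-iodoprop-2-en-1-yl]-2-nonadecyloxirane | CCCCCCCCCCCCCCCCCCC[C@@]1(CO1)C/C=C\I
F11 | step 5 | (S)-3-(prop-2-en-1-yl)docosane-1,3-diol | CCCCCCCCCCCCCCCCCCC[C@@](O)(CCO)CC=C
F12 | step 5 | (R)-3,5-dihydroxy-3-nonadecylpentanal (open form of the lactol) | CCCCCCCCCCCCCCCCCCC[C@@](O)(CCO)CC=O
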